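The route rests on disconnecting the C6–C11 bond between the spiro carbon and the gem-dimethyl carbon. Chamigrane numbering is used: ring B is C1H2–C2(Br)=C3(Me)–C4H2–C5H2–C6 and ring A is C6–C7(Me)=C8H–C9H(OH)–C10H(Br)–C11Me2. The feature exploited is that C11–C10–C9–C8 is a 1,1-dimethylallyl unit on a ring B carbon that carries the future C7 as a carboxyl group. An Ireland–Claisen rearrangement of the 4-methylpent-3-en-2-yl ester of a carvone-derived ring B acid (C2 ketal, C3 methyl as relay) forms this vicinal quaternary bond and the C6 stereocentre in one operation. Ring A is closed later by C8-to-C7 acylation.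

Key step: step 6

Remark: alcohol 6 is used as the racemate and the side-chain alkene of 9–14 is drawn E; both elements are erased before the target, whereas the diastereomeric purity at C3 secured at compound 3 becomes the enantiomeric purity of everything after step 6.

Step 1
Reactants: 1 (S)-(+)-carvone
Product: 2 trans-dihydrocarvone [(2S,5S)-2-methyl-5-(prop-1-en-2-yl)cyclohexan-1-one; its C2 and C5 are the later C3 and C6]
Conditions: LiBH(s-Bu)3, THF, −78 °C; aq. NH4Cl
Reagents that add atoms: none
Why: Conjugate reduction of the β-unsubstituted enone by the hindered borohydride (1,4-hydride addition) gives the lithium enolate, and protonation along the axial trajectory with the isopropenyl group equatorial should place the new methyl equatorial, that is trans (3S in chamigrane numbering), which is also the more stable epimer.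

Step 2
Reactants: 2 trans-dihydrocarvone
Product: 3 dioxolane of 2 [(6S,9S)-6-methyl-9-(prop-1-en-2-yl)-1,4-dioxaspiro[4.5]decane]
Conditions: HOCH2CH2OH, p-TsOH (cat.), benzene, reflux, Dean–Stark
Reagents that add atoms: ethylene glycol, OCCO
Why: Acid-catalysed dioxolane formation with azeotropic removal of water masks the ketone and installs the C2 oxygen that later screens one face of C6; the minor cis (3R) isomer is removed here by chromatography, because after enolisation of C6 in step 6 the diastereomeric purity at C3 becomes the enantiomeric purity of every later compound.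

Step 3
Reactants: 3 dioxolane of trans-dihydrocarvone
Product: 4 ketal methyl ketone [1-[(7S,10S)-10-methyl-1,4-dioxaspiro[4.5]decan-7-yl]ethan-1-one]
Conditions: O3, CH2Cl2/MeOH, NaHCO3, −78 °C; then Me2S
Reagents that add atoms: ozone, O=[O+][O-]
Why: Ozonolysis with reductive work-up cleaves the only C=C bond, a 1,1-disubstituted alkene, to the methyl ketone and formaldehyde, and the bicarbonate buffer protects the dioxolane.

Step 4
Reactants: 4 ketal methyl ketone
Product: 5 ring B acid [(7S,10S)-10-methyl-1,4-dioxaspiro[4.5]decane-7-carboxylic acid; carboxyl on C6 trans to the C3 methyl]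
Conditions: Br2, NaOH, H2O/1,4-dioxane, 0 °C; then aq. NaH2PO4 to pH 5
Reagents that add atoms: sodium hydroxide, [Na+].[OH-]
Why: Haloform oxidation: exhaustive bromination of the methyl group through its kinetically favoured enolate and cleavage of the tribromomethyl ketone by hydroxide give the carboxylate, the ketal is stable to base and to the buffered acidification, and C3 is not enolisable so its configuration is kept (epimerisation at C6 would be harmless because C6 is flattened in step 6).

Step 5
Reactants: 5 ring B acid; 6 rac-4-methylpent-3-en-2-ol
Product: 7 allylic ester [4-methylpent-3-en-2-yl (7S,10S)-10-methyl-1,4-dioxaspiro[4.5]decane-7-carboxylate; both carbinol epimers]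
Conditions: DCC, DMAP (cat.), CH2Cl2, 0 °C → rt
Reagents that add atoms: none
Why: Steglich esterification under neutral conditions acylates the secondary allylic alcohol without ionising it or opening the ketal, and the carbinol carbon is deliberately left racemic because it becomes an alkene carbon in step 6.

Step 6
Reactants: 7 allylic ester
Product: 10 rearranged acid [(7R,10S)-10-methyl-7-[(3E)-2-methylpent-3-en-2-yl]-1,4-dioxaspiro[4.5]decane-7-carboxylic acid; C11 on C6 trans to the C3 methyl], via silyl ketene acetal 8 (not isolated), via trimethylsilyl ester 9 (not isolated)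
Conditions: LiN(i-Pr)2, THF, −78 °C; Me3SiCl, −78 → 23 °C; then PhMe, 80 °C; H2O work-up at pH 5
Reagents that add atoms: none
Why: Deprotonation at C6, the only enolisable position of the ester, and O-silylation give the exocyclic silyl ketene acetal 8, which undergoes a concerted suprafacial [3,3] sigmatropic shift through a six-membered chair-like transition state in which the C6–C11 bond forms as the allylic C9–O bond breaks and the alkene moves to C9=C10. The reaction type is the Ireland–Claisen rearrangement of γ,γ-dimethylallyl esters of α-branched cycloalkanecarboxylic acids, an established way to join two fully substituted carbons that no enolate alkylation with a tertiary electrophile could join. No ring is closed in this step. C6 is the only new stereocentre and is controlled by the ring B chair that keeps the C3 methyl equatorial: the axial C2 ketal oxygen and the axial C4 hydrogen screen the axial face of C6, so C11 should enter equatorially, trans to the C3 methyl, leaving the carboxyl group axial. This facial selectivity is the only selectivity the step needs and is expected to be useful but not complete, since it depends on the equatorial preference of one methyl group. The ketene acetal geometry, the carbinol configuration and the geometry of the new alkene are all erased later, and the minor C6 epimer is a diastereomer that is removed at ester 11 before the ketal is opened.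

Step 7
Reactants: 10 rearranged acid
Product: 11 ketal methyl ester [methyl (7R,10S)-10-methyl-7-[(3E)-2-methylpent-3-en-2-yl]-1,4-dioxaspiro[4.5]decane-7-carboxylate]
Conditions: MeI, K2CO3, DMF, rt
Reagents that add atoms: iodomethane, CI
Why: Carboxylate SN2 O-methylation succeeds where Fischer esterification of this doubly neopentyl acid would stall and spares the ketal, and the minor C6 epimer from step 6 is separated here by chromatography while C3 is still configurationally fixed.

Step 8
Reactants: 11 ketal methyl ester
Product: 12 keto ester [methyl (1R,4S)-4-methyl-1-[(3E)-2-methylpent-3-en-2-yl]-3-oxocyclohexane-1-carboxylate]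
Conditions: 1 M HCl, THF, rt
Reagents that add atoms: water, O
Why: Acid-catalysed acetal hydrolysis releases the C2 ketone under conditions that leave the hindered ester and the isolated alkene alone; C3 may now epimerise, which is of no consequence because it becomes an alkene carbon in step 9.

Step 9
Reactants: 12 keto ester
Product: 13 enol triflate [methyl (1R)-4-methyl-1-[(3E)-2-methylpent-3-en-2-yl]-3-(trifluoromethanesulfonyloxy)cyclohex-3-ene-1-carboxylate; C2=C3 double bond]
Conditions: Tf2O, 2,6-di-tert-butyl-4-methylpyridine, CH2Cl2, 0 °C → rt
Reagents that add atoms: trifluoromethanesulfonic anhydride, O=S(=O)(OS(=O)(=O)C(F)(F)F)C(F)(F)F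
Why: Enol triflate formation by O-sulfonylation and loss of a proton to the hindered pyridine should follow thermodynamic, Zaitsev-type control toward the tetrasubstituted C2=C3 enol derivative, helped by the shielding of the C1 hydrogens by the fully substituted C6, and a minor C1=C2 regioisomer would be a separable constitutional isomer.

Step 10
Reactants: 13 enol triflate
Product: 14 vinyl bromide ester [methyl (1R)-3-bromo-4-methyl-1-[(3E)-2-methylpent-3-en-2-yl]cyclohex-3-ene-1-carboxylate]
Conditions: Ni(cod)2 (10 mol%), LiBr, DMA/THF, rt
Reagents that add atoms: lithium bromide, [Li+].[Br-]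
Why: Nickel-catalysed halogen exchange of an alkenyl triflate, which proceeds by oxidative addition of zerovalent nickel into the C–O bond, exchange of triflate for bromide at the metal and C–Br reductive elimination, is known for cyclic fully substituted enol triflates and tolerates esters and isolated alkenes.

Step 11
Reactants: 14 vinyl bromide ester
Product: 15 C9 methyl ketone ester [methyl (1R)-3-bromo-4-methyl-1-(2-methyl-4-oxopentan-2-yl)cyclohex-3-ene-1-carboxylate]
Conditions: Pd(OAc)2 (5 mol%), 1,4-benzoquinone, aq. HBF4, DMA/MeCN/H2O, rt
Reagents that add atoms: water, O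
Why: Wacker oxidation of an internal alkene with divalent palladium under chloride-free acidic conditions: water should add to C9, the alkene carbon remote from the quaternary C11, β-hydride elimination can only occur from C9 and gives the enol of the methyl ketone, and the electron-poor tetrasubstituted vinyl bromide is neither hydrated nor inserted while the benzoquinone keeps palladium oxidised.

Step 12
Reactants: 15 C9 methyl ketone ester
Product: 16 spiro dione [(6R)-8-bromo-5,5,9-trimethylspiro[5.5]undec-8-ene-1,3-dione; carbonyls at C7 and C9]
Conditions: KOt-Bu, THF, 0 °C → rt; aq. HCl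
Reagents that add atoms: none
Why: Dieckmann-type intramolecular Claisen condensation in which the C8 enolate of the methyl ketone acylates at the C7 ester (6-exo-trig closure of ring A; the C10 enolate could only form a four-membered ring), driven to completion by deprotonation of the 1,3-dione despite the hindered ester.

Step 13
Reactants: 16 spiro dione
Product: 17 vinylogous ester [(6R)-8-bromo-3-methoxy-5,5,9-trimethylspiro[5.5]undeca-2,8-dien-1-one; methoxy on C9 and ketone at C7]
Conditions: MeOH, p-TsOH (cat.), reflux
Reagents that add atoms: methanol, CO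
Why: Acid-catalysed enol etherification of a cyclic 1,3-dione is reversible and should settle on the vinylogous ester with the methoxy group on C9, since both addition to the C7 carbonyl and an alkoxy group beside the spiro carbon are sterically disfavoured.

Step 14
Reactants: 17 vinylogous ester
Product: 19 spiro enone [(6R)-8-bromo-1,5,5,9-trimethylspiro[5.5]undeca-1,8-dien-3-one; C7(Me)=C8–C9=O], via tertiary allylic alcohol 18 (not isolated)
Conditions: MeLi, CeCl3, THF, −78 °C; then 1 M HCl, rt
Reagents that add atoms: methyllithium, [Li]C; water, O
Why: Stork–Danheiser transposition: the oxophilic, weakly basic methylcerium reagent adds 1,2 to the hindered C7 carbonyl without γ-deprotonation or bromine–metal exchange, and aqueous acid ionises the tertiary allylic alcohol, hydrolyses the enol ether and delivers the C7(Me)=C8–C9=O enone.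

Step 15
Reactants: 19 spiro enone
Product: 21 C10 bromo enone [(4S,6S)-4,8-dibromo-1,5,5,9-trimethylspiro[5.5]undeca-1,8-dien-3-one; bromine on C10 cis to C1], via silyl dienol ether 20 (not isolated)
Conditions: LiN(i-Pr)2, THF, −78 °C; Me3SiCl; then NBS, −78 → 0 °C
Reagents that add atoms: N-bromosuccinimide, BrN1C(=O)CCC1=O
Why: Kinetic deprotonation at C10 (the α′ position, faster than removal of a γ-hydrogen from the C7 methyl) gives the cross-conjugated dienolate, which is trapped as its silyl ether and brominated at C10 by NBS (electrophilic α-halogenation of a silyl enol ether); by analogy with closely related spiro dienol ethers, and not by a rigorous conformational argument, the bromine should enter on the ring A face that carries C1, opposite to the C5–C4 arm, giving the 10S epimer with a pseudoequatorial bromine.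

Step 16
Reactants: 21 C10 bromo enone
Product: 22 target [(3S,4S,6S)-4,8-dibromo-1,5,5,9-trimethylspiro[5.5]undeca-1,8-dien-3-ol; chamigrane locants 6S,9S,10S]
Conditions: NaBH4, CeCl3·7H2O, MeOH, −78 °C
Reagents that add atoms: none
Why: Luche reduction: the cerium-activated methoxyborohydride adds 1,2 to the enone, and axial approach of this small hydride to the half-chair in which the C10 bromine is pseudoequatorial (an axial bromine would be syn-diaxial to a ring B arm on C6) should give the pseudoequatorial 9S carbinol, trans to bromine, at a temperature where neither epimerisation at C10 nor epoxide formation is expected.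

Compound list
1 | (S)-(+)-carvone | CC1=CC[C@@H](CC1=O)C(C)=C | starting material
2 | trans-dihydrocarvone, (2S,5S)-2-methyl-5-(prop-1-en-2-yl)cyclohexan-1-one | C[C@H]1CC[C@@H](CC1=O)C(C)=C | intermediate
3 | (6S,9S)-6-methyl-9-(prop-1-en-2-yl)-1,4-dioxaspiro[4.5]decane | C[C@H]1CC[C@@H](CC12OCCO2)C(C)=C | intermediate
4 | 1-[(7S,10S)-10-methyl-1,4-dioxaspiro[4.5]decan-7-yl]ethan-1-one | C[C@H]1CC[C@@H](CC12OCCO2)C(C)=O | intermediate
5 | (7S,10S)-10-methyl-1,4-dioxaspiro[4.5]decane-7-carboxylic acid (ring B acid) | C[C@H]1CC[C@@H](CC12OCCO2)C(=O)O | intermediate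
6 | rac-4-methylpent-3-en-2-ol | CC(O)C=C(C)C | starting material
7 | 4-methylpent-3-en-2-yl (7S,10S)-10-methyl-1,4-dioxaspiro[4.5]decane-7-carboxylate (both carbinol epimers) | C[C@H]1CC[C@@H](CC12OCCO2)C(=O)OC(C)C=C(C)C | intermediate
8 | trimethylsilyl ketene acetal of 7 (exocyclic C6=C(OSiMe3)O-allyl, both geometries) | C[C@H]1CCC(CC12OCCO2)=C(O[Si](C)(C)C)OC(C)C=C(C)C | intermediate (not isolated)
9 | trimethylsilyl (7R,10S)-10-methyl-7-[(3E)-2-methylpent-3-en-2-yl]-1,4-dioxaspiro[4.5]decane-7-carboxylate | C[C@H]1CC[C@](CC12OCCO2)(C(=O)O[Si](C)(C)C)C(C)(C)/C=C/C | intermediate (not isolated)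
10 | (7R,10S)-10-methyl-7-[(3E)-2-methylpent-3-en-2-yl]-1,4-dioxaspiro[4.5]decane-7-carboxylic acid | C[C@H]1CC[C@](CC12OCCO2)(C(=O)O)C(C)(C)/C=C/C | intermediate
11 | methyl (7R,10S)-10-methyl-7-[(3E)-2-methylpent-3-en-2-yl]-1,4-dioxaspiro[4.5]decane-7-carboxylate | C[C@H]1CC[C@](CC12OCCO2)(C(=O)OC)C(C)(C)/C=C/C | intermediate
12 | methyl (1R,4S)-4-methyl-1-[(3E)-2-methylpent-3-en-2-yl]-3-oxocyclohexane-1-carboxylate | C[C@H]1CC[C@](CC1=O)(C(=O)OC)C(C)(C)/C=C/C | intermediate
13 | methyl (1R)-4-methyl-1-[(3E)-2-methylpent-3-en-2-yl]-3-(trifluoromethanesulfonyloxy)cyclohex-3-ene-1-carboxylate | CC1=C(OS(=O)(=O)C(F)(F)F)C[C@@](CC1)(C(=O)OC)C(C)(C)/C=C/C | intermediate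
14 | methyl (1R)-3-bromo-4-methyl-1-[(3E)-2-methylpent-3-en-2-yl]cyclohex-3-ene-1-carboxylate | CC1=C(Br)C[C@@](CC1)(C(=O)OC)C(C)(C)/C=C/C | intermediate
15 | methyl (1R)-3-bromo-4-methyl-1-(2-methyl-4-oxopentan-2-yl)cyclohex-3-ene-1-carboxylate | CC1=C(Br)C[C@@](CC1)(C(=O)OC)C(C)(C)CC(C)=O | intermediate
16 | (6R)-8-bromo-5,5,9-trimethylspiro[5.5]undec-8-ene-1,3-dione | O=C1CC(=O)CC(C)(C)[C@]12CCC(C)=C(Br)C2 | intermediate
17 | (6R)-8-bromo-3-methoxy-5,5,9-trimethylspiro[5.5]undeca-2,8-dien-1-one | O=C1C=C(OC)CC(C)(C)[C@]12CCC(C)=C(Br)C2 | intermediate
18 | 8-bromo-3-methoxy-1,5,5,9-tetramethylspiro[5.5]undeca-2,8-dien-1-ol (C7 carbinol, both epimers, spiro centre as in 17) | CC1(O)C=C(OC)CC(C)(C)[C@]12CCC(C)=C(Br)C2 | intermediate (not isolated)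
19 | (6R)-8-bromo-1,5,5,9-trimethylspiro[5.5]undeca-1,8-dien-3-one | CC1=CC(=O)CC(C)(C)[C@]12CCC(C)=C(Br)C2 | intermediate
20 | trimethylsilyl dienol ether of 19 (C9–OSiMe3, C9=C10 and C7=C8 double bonds) | CC1=CC(O[Si](C)(C)C)=CC(C)(C)[C@]12CCC(C)=C(Br)C2 | intermediate (not isolated)
21 | (4S,6S)-4,8-dibromo-1,5,5,9-trimethylspiro[5.5]undeca-1,8-dien-3-one | CC1=CC(=O)[C@@H](Br)C(C)(C)[C@]12CCC(C)=C(Br)C2 | intermediate
22 | (3S,4S,6S)-4,8-dibromo-1,5,5,9-trimethylspiro[5.5]undeca-1,8-dien-3-ol (CNP0268938.1) | CC1=C[C@H](O)[C@@H](Br)C(C)(C)[C@]12CCC(C)=C(Br)C2 | target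

Total step count: 16. Longest linear sequence: 16 steps from 1; alcohol 6 is bought and enters in step 5.

Steps most likely to fail

Step 16. The hydride may arrive mainly on the equatorial face of C9, because the axial approach passes the axial methyl on C11; this would give the axial carbinol, cis to bromine. The fallback accepts this sense and corrects it by inversion. It sets out from 21, which is reduced with the bulky hydride i-Bu2AlH (toluene, −78 °C) to give the 9-epi alcohol F5 deliberately. Mitsunobu reaction of F5 with 4-nitrobenzoic acid (PPh3, diisopropyl azodicarboxylate, THF) should give the inverted 4-nitrobenzoate F6; SN2′ attack is blocked because C7 is fully substituted. Cold methanolysis of F6 (K2CO3, MeOH, 0 °C) returns to the route at 22.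

Step 11. Coordination and hydroxypalladation of the 1,2-disubstituted alkene may be too slow beside the quaternary C11, or water may add in part at C10. The fallback replaces the direct oxidation by hydroboration and alcohol oxidation. It sets out from 14: 9-borabicyclo[3.3.1]nonane in THF at reflux should place boron on C9, remote from the quaternary carbon, giving the B-alkyl borane F1. Oxidation of F1 with NaBO3·4H2O gives the C9 secondary alcohol F2 (both epimers). Dess–Martin periodinane then oxidises F2 to the methyl ketone, and the route is rejoined at 15.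

Step 15. The bromine may be delivered mainly to the face of C10 that carries the C5–C4 arm, or with little preference; the two epimers are separable diastereomers. The fallback sets C10 by protonation instead of by bromination. It sets out from 19, brominated as in step 15, and takes on the 10-epi bromo enone F3. LiN(SiMe3)2 in THF at −78 °C converts F3 into the lithium bromodienolate F4. Kinetic protonation of F4 with acetic acid at −78 °C should put the proton on the face that the electrophilic bromine preferred, which leaves the bromine on the C1 face; the route is rejoined at 21.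

Further compounds
F1 | step 11 | methyl (1R)-3-bromo-1-[4-(9-borabicyclo[3.3.1]nonan-9-yl)-2-methylpentan-2-yl]-4-methylcyclohex-3-ene-1-carboxylate (boron on C9, both epimers) | CC1=C(Br)C[C@@](CC1)(C(=O)OC)C(C)(C)CC(C)B2C3CCCC2CCC3
F2 | step 11 | methyl (1R)-3-bromo-1-(4-hydroxy-2-methylpentan-2-yl)-4-methylcyclohex-3-ene-1-carboxylate (C9 alcohol, both epimers) | CC1=C(Br)C[C@@](CC1)(C(=O)OC)C(C)(C)CC(C)O
F3 | step 15 | (4R,6S)-4,8-dibromo-1,5,5,9-trimethylspiro[5.5]undeca-1,8-dien-3-one (10-epi bromo enone) | CC1=CC(=O)[C@H](Br)C(C)(C)[C@]12CCC(C)=C(Br)C2
F4 | step 15 | lithium dienolate of F3 (C9–OLi, C9=C10 bearing bromine) | CC1=CC(O[Li])=C(Br)C(C)(C)[C@]12CCC(C)=C(Br)C2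
F5 | step 16 | (3R,4S,6S)-4,8-dibromo-1,5,5,9-trimethylspiro[5.5]undeca-1,8-dien-3-ol (9-epi alcohol, cis bromohydrin) | CC1=C[C@@H](O)[C@@H](Br)C(C)(C)[C@]12CCC(C)=C(Br)C2
F6 | step 16 | (3S,4S,6S)-4,8-dibromo-1,5,5,9-trimethylspiro[5.5]undeca-1,8-dien-3-yl 4-nitrobenzoate | CC1=C[C@H](OC(=O)c3ccc(cc3)[N+](=O)[O-])[C@@H](Br)C(C)(C)[C@]12CCC(C)=C(Br)C2
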